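## Retrosynthetic overview

1. The target is an unsymmetrical C4–O–C4 ether of two C2-epimeric 7,8,4'-trihydroxyflavan-3,4-diol units: unit A is all-cis (2R,3R,4R), unit B is 2,3-trans-3,4-cis (2S,3R,4R). The ether is cut so that unit B keeps its O4 (alcohol 17) and unit A is the C4 electrophile (epoxide 12).
2. Unit A: anti opening of the epoxide sets C4 cis to the 2-aryl group; C3 is then corrected by oxidation and hydride delivery anti to both substituents.
3. Unit B: OsO4 adds anti to the 2-aryl group of the flavene; the equatorial 3-OH is then benzylated through the stannylene acetal.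
4. The two flavenes (11, 14) are enantiomers. Ring C of each is closed by ring-closing metathesis of an allyl aryl ether (10, 13). Both ethers come from one batch of lithium aryloxide 9 (from phenol 4) and one cinnamyl carbonate (8) by Ir-catalysed allylic etherification with the two hands of one ligand.
5. Ring order: ring C of unit A (step 9) and ring C of unit B (step 12) in parallel, then ether union, C3 inversion and global debenzylation.

Assumption: the (Sa,Sc,Sc) ligand is taken to give the (S)-ether and the (Ra,Rc,Rc) ligand the (R)-ether, as recalled for cinnamyl carbonates with N- and O-nucleophiles; if the sense is the reverse, the two ligands are simply exchanged, since both enantiomers are made.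

## Route

Step 1
Reactants: 1 2,3,4-trihydroxybenzaldehyde
Product: 2 2,3,4-tris(benzyloxy)benzaldehyde
Conditions: BnBr (3.6 equiv), K2CO3, DMF, 60 °C, N2
Reagents that add atoms: benzyl bromide, BrCc1ccccc1
Why: Exhaustive Williamson ether synthesis of the three phenols avoids the regioisomer mixtures of a partial benzylation.

Step 2
Reactants: 2 2,3,4-tris(benzyloxy)benzaldehyde
Product: 3 3,4-bis(benzyloxy)-2-hydroxybenzaldehyde
Conditions: MgBr2·OEt2 (1.5 equiv), toluene/Et2O, reflux; then 1 M HCl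
Reagents that add atoms: none
Why: Chelation of magnesium between the aldehyde oxygen and the ortho ether oxygen activates only that benzyl group for SN2 removal by bromide (chelation-controlled ortho-debenzylation).

Step 3
Reactants: 3 3,4-bis(benzyloxy)-2-hydroxybenzaldehyde
Product: 4 2,3-bis(benzyloxy)-6-ethenylphenol
Conditions: Ph3PCH3Br (2.5 equiv), KOt-Bu (2.5 equiv), THF, 0 °C to rt
Reagents that add atoms: methyltriphenylphosphonium bromide (as its ylide), C[P+](c1ccccc1)(c1ccccc1)c1ccccc1.[Br-]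
Why: Wittig methylenation works on salicylaldehydes when a second equivalent of ylide is used to take up the phenolic proton.

Step 4
Reactants: 5 4-(benzyloxy)benzaldehyde
Product: 6 ethyl (E)-3-[4-(benzyloxy)phenyl]prop-2-enoate
Conditions: Ph3P=CHCO2Et, toluene, 80 °C
Reagents that add atoms: ethyl (triphenylphosphoranylidene)acetate, CCOC(=O)C=P(c1ccccc1)(c1ccccc1)c1ccccc1
Why: Wittig olefination with a stabilised ylide gives the (E)-cinnamate with high selectivity.

Step 5
Reactants: 6 ethyl (E)-3-[4-(benzyloxy)phenyl]prop-2-enoate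
Product: 7 (E)-3-[4-(benzyloxy)phenyl]prop-2-en-1-ol
Conditions: i-Bu2AlH (2.5 equiv), CH2Cl2, −78 °C; aq. potassium sodium tartrate
Reagents that add atoms: none
Why: i-Bu2AlH reduces the conjugated ester 1,2 to the allylic alcohol without touching the alkene.

Step 6
Reactants: 7 (E)-3-[4-(benzyloxy)phenyl]prop-2-en-1-ol
Product: 8 (E)-3-[4-(benzyloxy)phenyl]prop-2-en-1-yl methyl carbonate
Conditions: ClCO2Me, pyridine, CH2Cl2, 0 °C
Reagents that add atoms: methyl chloroformate, COC(Cl)=O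
Why: O-acylation gives the linear allylic carbonate that Ir catalysts ionise readily.

Step 7
Reactants: 4 2,3-bis(benzyloxy)-6-ethenylphenol
Product: 9 lithium 2,3-bis(benzyloxy)-6-ethenylphenolate
Conditions: n-BuLi (0.98 equiv, hexanes), THF, 0 °C, Ar; volatiles removed, solid washed with pentane and dried in vacuo; stored under Ar and divided between steps 8 and 11
Reagents that add atoms: n-butyllithium, [Li]CCCC
Why: Acid–base metalation of the phenol is far faster than any addition of the alkyllithium to the styrene, and the salt-free preformed lithium aryloxide is the nucleophile that Ir-catalysed allylic etherification needs.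

Step 8
Reactants: 9 lithium 2,3-bis(benzyloxy)-6-ethenylphenolate; 8 (E)-3-[4-(benzyloxy)phenyl]prop-2-en-1-yl methyl carbonate
Product: 10 1,2-bis(benzyloxy)-3-{[(1S)-1-[4-(benzyloxy)phenyl]prop-2-en-1-yl]oxy}-4-ethenylbenzene
Conditions: 9 (1.5 equiv), [Ir(cod)Cl]2 (2 mol %), (Sa,Sc,Sc)-O,O'-(1,1'-binaphthalene-2,2'-diyl) N,N-bis(1-phenylethyl)phosphoramidite (4 mol %), THF, 50 °C
Reagents that add atoms: none
Why: Ir-catalysed enantioselective allylic etherification puts the aryloxide on the substituted allyl terminus, and the ligand hand sets the (S) carbinol centre that becomes C2 of unit A.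

Step 9
Reactants: 10 the (S)-allyl aryl ether
Product: 11 (2S)-7,8-bis(benzyloxy)-2-[4-(benzyloxy)phenyl]-2H-chromene
Conditions: second-generation Grubbs catalyst, (H2IMes)(PCy3)Cl2Ru=CHPh (3 mol %), CH2Cl2 (0.02 M), 40 °C, dark
Reagents that add atoms: none
Why: Ring-closing metathesis of the styrene and allyl ether alkenes closes the six-membered ring C with loss of ethene and does not touch the stereocentre.

Step 10
Reactants: 11 the (2S)-flavene
Product: 12 (2R,3S,4S)-7,8-bis(benzyloxy)-2-[4-(benzyloxy)phenyl]-3,4-epoxychromane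
Conditions: dimethyldioxirane (1.2 equiv, acetone solution), CH2Cl2, −40 to 0 °C; volatiles removed cold, used at once
Reagents that add atoms: dimethyldioxirane, CC1(C)OO1
Why: Neutral epoxidation of the electron-rich C3=C4 bond occurs on the face opposite the 2-aryl group, giving the trans epoxide (the C2 descriptor changes only through CIP priorities).

Step 11
Reactants: 9 lithium 2,3-bis(benzyloxy)-6-ethenylphenolate; 8 (E)-3-[4-(benzyloxy)phenyl]prop-2-en-1-yl methyl carbonate
Product: 13 1,2-bis(benzyloxy)-3-{[(1R)-1-[4-(benzyloxy)phenyl]prop-2-en-1-yl]oxy}-4-ethenylbenzene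
Conditions: 9 (1.5 equiv), [Ir(cod)Cl]2 (2 mol %), (Ra,Rc,Rc)-O,O'-(1,1'-binaphthalene-2,2'-diyl) N,N-bis(1-phenylethyl)phosphoramidite (4 mol %), THF, 50 °C
Reagents that add atoms: none
Why: The same Ir-catalysed allylic etherification with the mirror-image ligand sets the (R) centre that becomes C2 of unit B.

Step 12
Reactants: 13 the (R)-allyl aryl ether
Product: 14 (2R)-7,8-bis(benzyloxy)-2-[4-(benzyloxy)phenyl]-2H-chromene
Conditions: second-generation Grubbs catalyst, (H2IMes)(PCy3)Cl2Ru=CHPh (3 mol %), CH2Cl2 (0.02 M), 40 °C, dark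
Reagents that add atoms: none
Why: Ring-closing metathesis closes ring C of unit B exactly as in step 9.

Step 13
Reactants: 14 the (2R)-flavene
Product: 15 (2S,3R,4R)-7,8-bis(benzyloxy)-2-[4-(benzyloxy)phenyl]chromane-3,4-diol
Conditions: OsO4 (2 mol %), N-methylmorpholine N-oxide (1.5 equiv), acetone/H2O 5:1, rt
Reagents that add atoms: N-methylmorpholine N-oxide, C[N+]1([O-])CCOCC1; water, O (both oxygen atoms reach the alkene through OsO4)
Why: Upjohn syn-dihydroxylation adds both oxygens from the face opposite the 2-aryl group, giving the 2,3-trans-3,4-cis diol with C3 and C4 as in unit B.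

Step 14
Reactants: 15 the 2,3-trans-3,4-cis diol
Product: 17 (2S,3R,4R)-3,7,8-tris(benzyloxy)-2-[4-(benzyloxy)phenyl]chroman-4-ol, via stannylene acetal 16 (not isolated)
Conditions: Bu2SnO (1.1 equiv), toluene, reflux (−H2O); then BnBr, CsF, DMF, rt
Reagents that add atoms: benzyl bromide, BrCc1ccccc1
Why: Stannylene-mediated monoalkylation of a cis-diol goes to the equatorial oxygen, here O3, leaving the pseudo-axial benzylic 4-OH free as the nucleophile.

Step 15
Reactants: 12 the trans epoxide (1.5 equiv); 17 the 3-O-benzyl 4-alcohol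
Product: 18 (2R,3S,4R)-7,8-bis(benzyloxy)-2-[4-(benzyloxy)phenyl]-4-{[(2S,3R,4R)-3,7,8-tris(benzyloxy)-2-[4-(benzyloxy)phenyl]chroman-4-yl]oxy}chroman-3-ol
Conditions: ZnCl2 (1.2 equiv, 1 M in Et2O), 4 Å molecular sieves, THF, −78 to 0 °C
Reagents that add atoms: none
Why: Lewis-acid-promoted epoxide opening at the benzylic C4 (stabilised by the para 7-oxygen) proceeds anti to the epoxide oxygen, as in the opening of 1,2-anhydro sugars, so the new C4–O bond is cis to the 2-aryl group while the C4 centre of 17 is untouched.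

Step 16
Reactants: 18 the coupled 3-alcohol
Product: 19 (2R,4R)-7,8-bis(benzyloxy)-2-[4-(benzyloxy)phenyl]-4-{[(2S,3R,4R)-3,7,8-tris(benzyloxy)-2-[4-(benzyloxy)phenyl]chroman-4-yl]oxy}chroman-3-one
Conditions: Dess–Martin periodinane (1.5 equiv), pyridine, CH2Cl2, 0 °C to rt
Reagents that add atoms: none
Why: Dess–Martin oxidation of the only free hydroxyl under buffered conditions gives the flavan-3-one without epimerising C2 or C4, whose cis arrangement is in any case the stable one.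

Step 17
Reactants: 19 the flavan-3-one
Product: 20 (2R,3R,4R)-7,8-bis(benzyloxy)-2-[4-(benzyloxy)phenyl]-4-{[(2S,3R,4R)-3,7,8-tris(benzyloxy)-2-[4-(benzyloxy)phenyl]chroman-4-yl]oxy}chroman-3-ol
Conditions: LiBH(s-Bu)3 (1.5 equiv), THF, −78 °C; then H2O
Reagents that add atoms: none
Why: The bulky hydride attacks the ketone from the face opposite the cis 2-aryl and 4-alkoxy groups, giving the axial all-cis 3-alcohol, as in the catechin-to-epicatechin inversion.

Step 18
Reactants: 20 the heptabenzyl ether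
Product: 21 (2R,3R,4R)-2-(4-hydroxyphenyl)-4-{[(2S,3R,4R)-3,7,8-trihydroxy-2-(4-hydroxyphenyl)chroman-4-yl]oxy}chromane-3,7,8-triol
Conditions: H2 (1 atm), Pd(OH)2/C, THF/MeOH 1:1, rt, neutral, stopped at completion
Reagents that add atoms: none
Why: Neutral hydrogenolysis removes the seven O-benzyl groups, while the hindered, para-oxygenated secondary C4–O–C4 ether should be cleaved much more slowly in the absence of acid.

## Compound list

1 | 2,3,4-trihydroxybenzaldehyde | O=Cc1ccc(O)c(O)c1O | starting material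
2 | 2,3,4-tris(benzyloxy)benzaldehyde | O=Cc1ccc(OCc2ccccc2)c(OCc2ccccc2)c1OCc1ccccc1 | intermediate
3 | 3,4-bis(benzyloxy)-2-hydroxybenzaldehyde | O=Cc1ccc(OCc2ccccc2)c(OCc2ccccc2)c1O | intermediate
4 | 2,3-bis(benzyloxy)-6-ethenylphenol | C=Cc1ccc(OCc2ccccc2)c(OCc2ccccc2)c1O | intermediate
5 | 4-(benzyloxy)benzaldehyde | O=Cc1ccc(OCc2ccccc2)cc1 | starting material
6 | ethyl (E)-3-[4-(benzyloxy)phenyl]prop-2-enoate | CCOC(=O)/C=C/c1ccc(OCc2ccccc2)cc1 | intermediate
7 | (E)-3-[4-(benzyloxy)phenyl]prop-2-en-1-ol | OC/C=C/c1ccc(OCc2ccccc2)cc1 | intermediate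
8 | (E)-3-[4-(benzyloxy)phenyl]prop-2-en-1-yl methyl carbonate | COC(=O)OC/C=C/c1ccc(OCc2ccccc2)cc1 | intermediate
9 | lithium 2,3-bis(benzyloxy)-6-ethenylphenolate | [Li+].[O-]c1c(C=C)ccc(OCc2ccccc2)c1OCc1ccccc1 | intermediate
10 | 1,2-bis(benzyloxy)-3-{[(1S)-1-[4-(benzyloxy)phenyl]prop-2-en-1-yl]oxy}-4-ethenylbenzene | c1ccccc1COc1ccc([C@H](C=C)Oc2c(C=C)ccc(OCc3ccccc3)c2OCc2ccccc2)cc1 | intermediate
11 | (2S)-7,8-bis(benzyloxy)-2-[4-(benzyloxy)phenyl]-2H-chromene | c1ccccc1COc1ccc([C@H]2Oc3c(ccc(OCc4ccccc4)c3OCc3ccccc3)C=C2)cc1 | intermediate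
12 | (2R,3S,4S)-7,8-bis(benzyloxy)-2-[4-(benzyloxy)phenyl]-3,4-epoxychromane (oxirane trans to the aryl group) | c1ccccc1COc1ccc([C@H]2Oc3c(ccc(OCc4ccccc4)c3OCc3ccccc3)[C@@H]5O[C@@H]52)cc1 | intermediate
13 | 1,2-bis(benzyloxy)-3-{[(1R)-1-[4-(benzyloxy)phenyl]prop-2-en-1-yl]oxy}-4-ethenylbenzene | c1ccccc1COc1ccc([C@@H](C=C)Oc2c(C=C)ccc(OCc3ccccc3)c2OCc2ccccc2)cc1 | intermediate
14 | (2R)-7,8-bis(benzyloxy)-2-[4-(benzyloxy)phenyl]-2H-chromene | c1ccccc1COc1ccc([C@@H]2Oc3c(ccc(OCc4ccccc4)c3OCc3ccccc3)C=C2)cc1 | intermediate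
15 | (2S,3R,4R)-7,8-bis(benzyloxy)-2-[4-(benzyloxy)phenyl]chromane-3,4-diol (2,3-trans-3,4-cis) | c1ccccc1COc1ccc([C@@H]2Oc3c(ccc(OCc4ccccc4)c3OCc3ccccc3)[C@@H](O)[C@H]2O)cc1 | intermediate
16 | 3,4-O-dibutylstannylene acetal of 15 (not isolated) | c1ccccc1COc1ccc([C@@H]2Oc3c(ccc(OCc4ccccc4)c3OCc3ccccc3)[C@H]5O[Sn](CCCC)(CCCC)O[C@H]52)cc1 | intermediate
17 | (2S,3R,4R)-3,7,8-tris(benzyloxy)-2-[4-(benzyloxy)phenyl]chroman-4-ol | c1ccccc1COc1ccc([C@@H]2Oc3c(ccc(OCc4ccccc4)c3OCc3ccccc3)[C@@H](O)[C@H]2OCc5ccccc5)cc1 | intermediate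
18 | (2R,3S,4R)-7,8-bis(benzyloxy)-2-[4-(benzyloxy)phenyl]-4-{[(2S,3R,4R)-3,7,8-tris(benzyloxy)-2-[4-(benzyloxy)phenyl]chroman-4-yl]oxy}chroman-3-ol | c1ccccc1COc1ccc([C@H]2Oc3c(ccc(OCc4ccccc4)c3OCc3ccccc3)[C@@H](O[C@@H]6c7ccc(OCc8ccccc8)c(OCc8ccccc8)c7O[C@@H](c7ccc(OCc8ccccc8)cc7)[C@@H]6OCc9ccccc9)[C@@H]2O)cc1 | intermediate
19 | (2R,4R)-7,8-bis(benzyloxy)-2-[4-(benzyloxy)phenyl]-4-{[(2S,3R,4R)-3,7,8-tris(benzyloxy)-2-[4-(benzyloxy)phenyl]chroman-4-yl]oxy}chroman-3-one | c1ccccc1COc1ccc([C@H]2Oc3c(ccc(OCc4ccccc4)c3OCc3ccccc3)[C@@H](O[C@@H]6c7ccc(OCc8ccccc8)c(OCc8ccccc8)c7O[C@@H](c7ccc(OCc8ccccc8)cc7)[C@@H]6OCc9ccccc9)C2=O)cc1 | intermediate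
20 | (2R,3R,4R)-7,8-bis(benzyloxy)-2-[4-(benzyloxy)phenyl]-4-{[(2S,3R,4R)-3,7,8-tris(benzyloxy)-2-[4-(benzyloxy)phenyl]chroman-4-yl]oxy}chroman-3-ol | c1ccccc1COc1ccc([C@H]2Oc3c(ccc(OCc4ccccc4)c3OCc3ccccc3)[C@@H](O[C@@H]6c7ccc(OCc8ccccc8)c(OCc8ccccc8)c7O[C@@H](c7ccc(OCc8ccccc8)cc7)[C@@H]6OCc9ccccc9)[C@H]2O)cc1 | intermediate
21 | (2R,3R,4R)-2-(4-hydroxyphenyl)-4-{[(2S,3R,4R)-3,7,8-trihydroxy-2-(4-hydroxyphenyl)chroman-4-yl]oxy}chromane-3,7,8-triol (CNP0241481.1) | Oc1ccc([C@H]2Oc3c(ccc(O)c3O)[C@@H](O[C@@H]3c4ccc(O)c(O)c4O[C@@H](c4ccc(O)cc4)[C@@H]3O)[C@H]2O)cc1 | target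

## Totals and risk steps

Total step count: 18.
Longest linear sequence: 12 steps (1, 2, 3, 7, 11, 12, 13, 14, 15, 16, 17, 18), which is 12 of 18.

Steps most likely to fail:

Step 15 (ether union). The epoxide is very labile, alcohol 17 is hindered, and a long-lived C4 cation could give some of the C4 epimer. Fallback, setting out from epoxide 12 and coming back at 18: 12 is opened at C4 with benzyl mercaptan (cat. ZnCl2, −40 °C) to the 3,4-trans 4-benzylsulfanylflavan-3-ol F1, which is benzoylated (BzCl, pyridine) to the 3-O-benzoate F2. AgBF4 in CH2Cl2 at 0 °C in the presence of 17 ionises the C–S bond; the benzoate bridges C4 from its own face, so 17 can enter only anti and gives the 3,4-trans ether benzoate F3 whatever the lifetime of the cation. K2CO3 in MeOH removes the benzoate and returns 18.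

Step 8 (and its mirror image, step 11). The aryloxide carries two ortho substituents, and the electron-rich cinnamyl system may give low branched selectivity or low ee. Fallback, setting out from aldehyde 5 and coming back at flavenes 11 and 14: 5 is condensed (KOH, EtOH) with 1-[3,4-bis(benzyloxy)-2-hydroxyphenyl]ethan-1-one F4, made by one selective benzylation of commercial 2,3,4-trihydroxyacetophenone, to give the 2'-hydroxychalcone F5. NaBH4 in refluxing 2-propanol reduces the carbonyl group to the racemic allylic alcohol F6, which on acidification with AcOH loses water and closes ring C to the racemic flav-3-ene, which is 11 and 14 in equal amounts. These are separated by preparative chromatography on a chiral stationary phase. Both enantiomers are needed, so the resolution wastes nothing, and steps 7, 8, 9, 11 and 12 are bypassed.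

Step 18 (global hydrogenolysis). The aliphatic 3-O-benzyl group of unit B is the slowest to fall, and the long exposure it needs puts the benzylic interflavanyl ether at risk. Fallback, setting out from diol 15 (through stannylene 16) and coming back at 21: quenching 16 with benzyl chloroformate instead of benzyl bromide gives the 3-O-benzyl carbonate F7. Steps 15 to 17 run on F7 give in turn the ether F8, the ketone F9 and the all-cis alcohol F10; LiBH(s-Bu)3 at −78 °C leaves the carbonate alone. In F10 every group to be removed is an aryl benzyl ether or a benzyl carbonate. All of these cleave within minutes over Pd/C under H2, so the hydrogenolysis can be stopped well before the interflavanyl ether is attacked, giving 21.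

## Further compounds

F1 | step 15 | 2,3-trans-3,4-trans-(2R)-4-(benzylsulfanyl)-7,8-bis(benzyloxy)-2-[4-(benzyloxy)phenyl]chroman-3-ol | c1ccccc1COc1ccc([C@H]2Oc3c(ccc(OCc4ccccc4)c3OCc3ccccc3)[C@@H](SCc5ccccc5)[C@@H]2O)cc1
F2 | step 15 | 3-O-benzoate of F1 | c1ccccc1COc1ccc([C@H]2Oc3c(ccc(OCc4ccccc4)c3OCc3ccccc3)[C@@H](SCc5ccccc5)[C@@H]2OC(=O)c6ccccc6)cc1
F3 | step 15 | 3-O-benzoate of 18 (benzoate on the 3-oxygen of unit A) | c1ccccc1COc1ccc([C@H]2Oc3c(ccc(OCc4ccccc4)c3OCc3ccccc3)[C@@H](O[C@@H]6c7ccc(OCc8ccccc8)c(OCc8ccccc8)c7O[C@@H](c7ccc(OCc8ccccc8)cc7)[C@@H]6OCc9ccccc9)[C@@H]2OC(=O)c5ccccc5)cc1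
F4 | step 8 | 1-[3,4-bis(benzyloxy)-2-hydroxyphenyl]ethan-1-one | CC(=O)c1ccc(OCc2ccccc2)c(OCc2ccccc2)c1O
F5 | step 8 | (E)-1-[3,4-bis(benzyloxy)-2-hydroxyphenyl]-3-[4-(benzyloxy)phenyl]prop-2-en-1-one | O=C(/C=C/c1ccc(OCc2ccccc2)cc1)c1ccc(OCc2ccccc2)c(OCc2ccccc2)c1O
F6 | step 8 | racemic (E)-1-[3,4-bis(benzyloxy)-2-hydroxyphenyl]-3-[4-(benzyloxy)phenyl]prop-2-en-1-ol | OC(/C=C/c1ccc(OCc2ccccc2)cc1)c1ccc(OCc2ccccc2)c(OCc2ccccc2)c1O
F7 | step 18 | benzyl (2S,3R,4R)-7,8-bis(benzyloxy)-2-[4-(benzyloxy)phenyl]-4-hydroxychroman-3-yl carbonate | c1ccccc1COc1ccc([C@@H]2Oc3c(ccc(OCc4ccccc4)c3OCc3ccccc3)[C@@H](O)[C@H]2OC(=O)OCc5ccccc5)cc1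
F8 | step 18 | analogue of 18 with a benzyl carbonate in place of the 3-O-benzyl ether of unit B | c1ccccc1COc1ccc([C@H]2Oc3c(ccc(OCc4ccccc4)c3OCc3ccccc3)[C@@H](O[C@@H]6c7ccc(OCc8ccccc8)c(OCc8ccccc8)c7O[C@@H](c7ccc(OCc8ccccc8)cc7)[C@@H]6OC(=O)OCc9ccccc9)[C@@H]2O)cc1
F9 | step 18 | analogue of 19 with a benzyl carbonate in place of the 3-O-benzyl ether of unit B | c1ccccc1COc1ccc([C@H]2Oc3c(ccc(OCc4ccccc4)c3OCc3ccccc3)[C@@H](O[C@@H]6c7ccc(OCc8ccccc8)c(OCc8ccccc8)c7O[C@@H](c7ccc(OCc8ccccc8)cc7)[C@@H]6OC(=O)OCc9ccccc9)C2=O)cc1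
F10 | step 18 | analogue of 20 with a benzyl carbonate in place of the 3-O-benzyl ether of unit B | c1ccccc1COc1ccc([C@H]2Oc3c(ccc(OCc4ccccc4)c3OCc3ccccc3)[C@@H](O[C@@H]6c7ccc(OCc8ccccc8)c(OCc8ccccc8)c7O[C@@H](c7ccc(OCc8ccccc8)cc7)[C@@H]6OC(=O)OCc9ccccc9)[C@H]2O)cc1
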